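The data come from a simulation on assumed constants.

You read the flask at 10 h, so the decision comes before charging it: with impurity up to 9.3 mM, do you leave free catalyst at 14 mM or change it, if target is to stay ahead of isomer of the product A?

| flask | substrate | free catalyst | impurity | remark | time |
|---|---|---|---|---|---|
| north | 0.72 M | 14 mM | 4.7 mM | run made earlier |  |
| north-west | 0.72 M | 14 mM | 7 mM | run made earlier |  |
| flask | 0.72 M | 14 mM | 9.3 mM |  | 10 h |

| run | time / h | isomer of the product A / % | target / % | substrate / % |
|---|---|---|---|---|
| north | 0.417 | 0 | 2.5 | 96.2 |
| north | 1.33 | 0 | 5.4 | 89.2 |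
| north | 2.00 | 0.1 | 7.3 | 84.7 |
| north | 3.00 | 0.2 | 11.3 | 78.3 |
| north | 5.00 | 0.7 | 17.3 | 69.1 |
| north | 6.00 | 0.6 | 18.7 | 63.9 |
| north-west | 0.417 | 0 | 2.4 | 96.6 |
| north-west | 1.33 | 0 | 6.3 | 88.9 |
| north-west | 2.00 | 0.2 | 8.4 | 85.3 |
| north-west | 3.00 | 0.4 | 11.8 | 79.6 |
| north-west | 5.00 | 1.3 | 16.5 | 69.0 |
| north-west | 6.00 | 0.9 | 20.0 | 66.5 |

(each reading ± 0.5 percentage points)

- what may be going on: substrate <-> target; target + free catalyst <-> isomer of the product A + free catalyst; isomer of the product A + free catalyst <-> isomer of the product B + free catalyst; isomer of the product B + free catalyst <-> substrate + free catalyst; free catalyst + impurity -> spent catalyst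

1. share of isomer of the product A in isomer of the product A plus target at 15 min
2. share of isomer of the product A in isomer of the product A plus target at 10 h
3. which of isomer of the product A and target there is more of at 10 h

Impurity takes free catalyst one for one, and every step beyond target carries free catalyst as a factor. Once the impurity has reacted, those steps are therefore pseudo-first-order, with a rate coefficient proportional to the charge of free catalyst minus the charge of impurity. For this flask that gives c_r = 4.70 mM, the residual free catalyst.

The earlier runs test this. What substrate, target and isomer of the product A together miss at 6.00 h must be isomer of the product B, and it reads 16.8 % in the north run and 12.6 % in the north-west run. Their ratio, a reading that carries the scatter of the readings behind it, is 0.750 and stands beside 0.753 for their c_r values of 9.30 mM and 7.00 mM.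

The flask has half the north c_r. The north-west run, with a larger c_r than the flask, reads a share of isomer of the product A of 4.31 % at 6.00 h. So my decision is to leave the charge as it is and expect target to lead.

The forecast agrees, with 0.2 % at 15 min, 7 % at 10 h and target ahead, and it reckons the catalyst as I do: “The flask should then have about 4.7 mM free catalyst.”

The flask gives 0.365 % at 15 min and 5.92 % at 10 h, with target ahead, 26.6 % against 1.68 %.

    substrate ⇌ target (K = 1.00, k = 0.0483 /h)
    target + free catalyst ⇌ isomer of the product A + free catalyst, rate k2*[free catalyst]*[target] forward; the back reaction follows from the equilibrium constant (K = 5.29, k = 1.43 /M/h)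
    isomer of the product A + free catalyst ⇌ isomer of the product B + free catalyst, rate k3*[free catalyst]*[isomer of the product A] forward; the back reaction follows from the equilibrium constant (K = 0.370, k = 0.346 /M/h)
    isomer of the product B + free catalyst ⇌ substrate + free catalyst, rate k4*[free catalyst]*[isomer of the product B] forward; the back reaction follows from the equilibrium constant (k = 1.78 /M/h)
    free catalyst + impurity → spent catalyst (k = 79.6 /M/h)

At 10.0 h the flask holds free catalyst at 34.1 % of its charge, or 4.77 mM against c_r of 4.70 mM, with impurity down to 0.809 % of its own charge. Charged with 0.056 M of free catalyst instead, the same flask has c_r = 46.7 mM, ten times as much and 83.4 % of that charge, and it stands at 83.4 % free catalyst. There the share at 10.0 h is 58.6 %, with more isomer of the product A, 18.7 %, than target, 13.2 %.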